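**Assumption:** methyl vanillate, O-benzylvanillin, homovanillic acid and (4S)-4-benzyl-1,3-oxazolidin-2-one are bought; TBS = tert-butyldimethylsilyl.

## Retrosynthetic overview

1. Target 30 ⇒ global desilylation and reductive auxiliary removal from syn-aldol adduct 28. Adduct 28 comes from dihydrobenzofuran-5-carbaldehyde 20 and homovanillyl imide 25 by an Evans syn aldol, which sets both side-chain stereocentres.
2. Aldehyde 20 ⇒ trans-dihydrobenzofuran ester 17 ⇒ acid-mediated C2–O closure of phenol-diol 16.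
3. Diol 16 ⇒ a first Evans syn aldol of the ring B arylacetyl imide 10 with O-benzylvanillin 11, which sets C3 of the benzofuran.
4. Imide 10 ⇒ methyl vanillate (O-allylation, Claisen rearrangement, oxidative cleavage); imide 25 ⇒ homovanillic acid.
5. Ring order: the three benzene rings are bought; the only ring built is the dihydrofuran (step 10), closed before the fragment union (step 16).

## Route

**Step 1**
Reactants: 1 methyl vanillate
Product: 2 methyl 3-methoxy-4-(prop-2-enyloxy)benzoate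
Conditions: allyl bromide, K2CO3, acetone, reflux
Reagents that add atoms: allyl bromide, C=CCBr
Why: Williamson ether synthesis, the phenoxide displacing the allylic bromide by SN2.

**Step 2**
Reactants: 2 methyl 3-methoxy-4-(prop-2-enyloxy)benzoate
Product: 3 methyl 4-hydroxy-3-methoxy-5-(prop-2-enyl)benzoate
Conditions: neat (or N,N-diethylaniline), 200 °C, N2
Reagents that add atoms: none
Why: Aromatic Claisen rearrangement, a [3,3]-sigmatropic shift that can only end at the single free ortho position before rearomatising.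

**Step 3**
Reactants: 3 methyl 4-hydroxy-3-methoxy-5-(prop-2-enyl)benzoate
Product: 4 methyl 4-(benzyloxy)-3-methoxy-5-(prop-2-enyl)benzoate
Conditions: BnBr, K2CO3, DMF, 60 °C
Reagents that add atoms: benzyl bromide, BrCc1ccccc1
Why: Williamson O-benzylation masks the ring B phenol for the enolate chemistry ahead.

**Step 4**
Reactants: 4 methyl 4-(benzyloxy)-3-methoxy-5-(prop-2-enyl)benzoate
Product: 6 methyl 4-(benzyloxy)-3-methoxy-5-(2-oxoethyl)benzoate, via secondary ozonide 5 (not isolated)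
Conditions: O3, CH2Cl2, −78 °C (Sudan Red end point); then Me2S, −78 °C → rt
Reagents that add atoms: ozone, [O-][O+]=O
Why: Ozonolysis with reductive work-up cuts the terminal alkene to the arylacetaldehyde, the alkene reacting far faster than the ester-deactivated arene.

**Step 5**
Reactants: 6 methyl 4-(benzyloxy)-3-methoxy-5-(2-oxoethyl)benzoate
Product: 7 [2-(benzyloxy)-3-methoxy-5-(methoxycarbonyl)phenyl]acetic acid
Conditions: NaClO2, NaH2PO4, 2-methylbut-2-ene, t-BuOH/H2O, rt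
Reagents that add atoms: sodium chlorite, [Na+].[O-]Cl=O
Why: Pinnick oxidation converts the enolisable aldehyde to the acid under buffered conditions that leave the benzyl ether and ester alone.

**Step 6**
Reactants: 7 [2-(benzyloxy)-3-methoxy-5-(methoxycarbonyl)phenyl]acetic acid; 8 (4S)-4-benzyl-1,3-oxazolidin-2-one
Product: 10 methyl 4-(benzyloxy)-3-{2-[(4S)-4-benzyl-2-oxo-1,3-oxazolidin-3-yl]-2-oxoethyl}-5-methoxybenzoate, via mixed pivalic anhydride 9 (not isolated)
Conditions: Et3N, t-BuCOCl, THF, −20 °C; then LiCl, 8, −20 °C → rt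
Reagents that add atoms: none
Why: N-acylation of the Evans auxiliary through the mixed anhydride, which is attacked at the unhindered arylacetyl carbonyl.

**Step 7**
Reactants: 10 ring B arylacetyl imide; 11 4-(benzyloxy)-3-methoxybenzaldehyde
Product: 14 methyl 4-(benzyloxy)-3-{(2S,3S)-1-[(4S)-4-benzyl-2-oxo-1,3-oxazolidin-3-yl]-3-[4-(benzyloxy)-3-methoxyphenyl]-3-hydroxy-1-oxopropan-2-yl}-5-methoxybenzoate, via Z-boron enolate 12 (not isolated), via boron aldolate 13 (not isolated)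
Conditions: Bu2BOTf, i-Pr2NEt, CH2Cl2, 0 °C; 11, −78 → 0 °C; then pH 7 buffer (NaH2PO4/Na2HPO4), MeOH, 30% H2O2, 0 °C
Reagents that add atoms: none
Why: Evans syn aldol reaction in which the Z-boron enolate reacts through a Zimmerman–Traxler chair on the face away from the auxiliary benzyl group, fixing the α-carbon (2S) that becomes C3 (R) of the benzofuran.

**Step 8**
Reactants: 14 syn-aldol adduct
Product: 15 methyl 4-(benzyloxy)-3-{(1S,2R)-1-[4-(benzyloxy)-3-methoxyphenyl]-1,3-dihydroxypropan-2-yl}-5-methoxybenzoate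
Conditions: NaBH4, THF/H2O (4:1), 0 °C → rt
Reagents that add atoms: none
Why: Reductive cleavage of the activated imide carbonyl by borohydride gives the 1,3-diol and free auxiliary while the aryl methyl ester is not reduced and neither stereocentre is touched (the descriptor change at C2 is only a priority change).

**Step 9**
Reactants: 15 dibenzyl diol
Product: 16 methyl 4-hydroxy-3-[(1S,2R)-1,3-dihydroxy-1-(4-hydroxy-3-methoxyphenyl)propan-2-yl]-5-methoxybenzoate
Conditions: H2 (1 atm), Pd/C, EtOAc/MeOH, rt, stopped at full debenzylation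
Reagents that add atoms: none
Why: Catalytic hydrogenolysis removes both aryl benzyl ethers much faster than the benzylic C–OH bond is cleaved under neutral conditions.

**Step 10**
Reactants: 16 bis-phenol diol
Product: 17 methyl (2S,3R)-2-(4-hydroxy-3-methoxyphenyl)-3-(hydroxymethyl)-7-methoxy-2,3-dihydro-1-benzofuran-5-carboxylate
Conditions: TsOH·H2O (10 mol%), MeCN, 0 °C → rt
Reagents that add atoms: none
Why: Acid-catalysed SN1 cyclodehydration in which the para-hydroxybenzylic alcohol ionises to a stabilised benzylic cation captured 5-exo by the ring B phenol, the aldol-derived C3 being untouched and C2 settling anti to the CH2OH group to give the trans (2S,3R) ring.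

**Step 11**
Reactants: 17 dihydrobenzofuran phenol-alcohol
Product: 18 methyl (2S,3R)-2-[4-(TBS-oxy)-3-methoxyphenyl]-3-[(TBS-oxy)methyl]-7-methoxy-2,3-dihydro-1-benzofuran-5-carboxylate
Conditions: TBSCl, imidazole, DMF, rt
Reagents that add atoms: tert-butyldimethylsilyl chloride, CC(C)(C)[Si](C)(C)Cl
Why: Imidazole-promoted silylation caps both the phenol and the primary alcohol for the reductions and the boron aldol to come.

**Step 12**
Reactants: 18 bis-TBS ester
Product: 19 {(2S,3R)-2-[4-(TBS-oxy)-3-methoxyphenyl]-3-[(TBS-oxy)methyl]-7-methoxy-2,3-dihydro-1-benzofuran-5-yl}methanol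
Conditions: i-Bu2AlH, CH2Cl2, −78 °C; then aq. potassium sodium tartrate
Reagents that add atoms: none
Why: Hydride reduction of the aryl ester to the benzylic alcohol at low temperature leaves both silyl ethers and the ring stereocentres intact.

**Step 13**
Reactants: 19 benzylic alcohol
Product: 20 (2S,3R)-2-[4-(TBS-oxy)-3-methoxyphenyl]-3-[(TBS-oxy)methyl]-7-methoxy-2,3-dihydro-1-benzofuran-5-carbaldehyde
Conditions: MnO2 (excess), CH2Cl2, rt
Reagents that add atoms: none
Why: MnO2 oxidation is selective for the electron-rich benzylic alcohol and stops at the aldehyde.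

**Step 14**
Reactants: 21 homovanillic acid
Product: 23 [4-(TBS-oxy)-3-methoxyphenyl]acetic acid, via bis-silyl compound 22 (not isolated)
Conditions: TBSCl, imidazole, DMF, rt; then AcOH/THF/H2O, rt
Reagents that add atoms: tert-butyldimethylsilyl chloride, CC(C)(C)[Si](C)(C)Cl
Why: Exhaustive silylation followed by selective hydrolysis of the much more labile silyl ester leaves the aryl silyl ether in place.

**Step 15**
Reactants: 23 [4-(TBS-oxy)-3-methoxyphenyl]acetic acid; 8 (4S)-4-benzyl-1,3-oxazolidin-2-one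
Product: 25 (4S)-4-benzyl-3-{[4-(TBS-oxy)-3-methoxyphenyl]acetyl}-1,3-oxazolidin-2-one, via mixed pivalic anhydride 24 (not isolated)
Conditions: Et3N, t-BuCOCl, THF, −20 °C; then LiCl, 8, −20 °C → rt
Reagents that add atoms: none
Why: N-acylation of the Evans auxiliary through the mixed anhydride, as in step 6.

**Step 16**
Reactants: 25 ring C arylacetyl imide; 20 dihydrobenzofuran-5-carbaldehyde
Product: 28 (4S)-4-benzyl-3-[(2S,3S)-2-[4-(TBS-oxy)-3-methoxyphenyl]-3-{(2S,3R)-2-[4-(TBS-oxy)-3-methoxyphenyl]-3-[(TBS-oxy)methyl]-7-methoxy-2,3-dihydro-1-benzofuran-5-yl}-3-hydroxypropanoyl]-1,3-oxazolidin-2-one, via Z-boron enolate 26 (not isolated), via boron aldolate 27 (not isolated)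
Conditions: 25 (1.3 equiv), Bu2BOTf, i-Pr2NEt, CH2Cl2, 0 °C; 20, −78 → 0 °C; then pH 7 buffer (NaH2PO4/Na2HPO4), MeOH, 30% H2O2, 0 °C
Reagents that add atoms: none
Why: Evans syn aldol reaction joining the two fragments, the Z-boron enolate adding through a Zimmerman–Traxler chair on the face away from the auxiliary benzyl group to set the (2S,3S) pair under auxiliary control, the remote ring stereocentres having no influence.

**Step 17**
Reactants: 28 syn-aldol adduct
Product: 29 (1S,2R)-2-[4-(TBS-oxy)-3-methoxyphenyl]-1-{(2S,3R)-2-[4-(TBS-oxy)-3-methoxyphenyl]-3-[(TBS-oxy)methyl]-7-methoxy-2,3-dihydro-1-benzofuran-5-yl}propane-1,3-diol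
Conditions: LiBH4, MeOH (3 equiv), THF, 0 °C
Reagents that add atoms: none
Why: Reductive cleavage of the imide gives the primary alcohol and free auxiliary without touching either new stereocentre (the (2S) centre is renamed (2R) only because CH2OH now ranks below the carbinol carbon).

**Step 18**
Reactants: 29 tris-TBS diol
Product: 30 (1S,2R)-1-[(2S,3R)-2-(4-hydroxy-3-methoxyphenyl)-3-(hydroxymethyl)-7-methoxy-2,3-dihydro-1-benzofuran-5-yl]-2-(4-hydroxy-3-methoxyphenyl)propane-1,3-diol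
Conditions: Bu4NF, AcOH (1:1, 4 equiv), THF, 0 °C → rt
Reagents that add atoms: none
Why: Fluoride-driven desilylation, buffered by acetic acid, frees the two phenols and the primary alcohol without acid that could ionise the benzylic alcohol or base that could open the dihydrobenzofuran.

## Compound list

1 | methyl 4-hydroxy-3-methoxybenzoate (methyl vanillate) | COC(=O)c1ccc(O)c(OC)c1 | starting material
2 | methyl 3-methoxy-4-(prop-2-enyloxy)benzoate | COC(=O)c1ccc(OCC=C)c(OC)c1 | intermediate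
3 | methyl 4-hydroxy-3-methoxy-5-(prop-2-enyl)benzoate | COC(=O)c1cc(CC=C)c(O)c(OC)c1 | intermediate
4 | methyl 4-(benzyloxy)-3-methoxy-5-(prop-2-enyl)benzoate | COC(=O)c1cc(CC=C)c(OCc2ccccc2)c(OC)c1 | intermediate
5 | methyl 4-(benzyloxy)-3-methoxy-5-(1,2,4-trioxolan-3-ylmethyl)benzoate (secondary ozonide, racemic at the trioxolane carbon, not isolated) | COC(=O)c1cc(CC2OCOO2)c(OCc2ccccc2)c(OC)c1 | intermediate
6 | methyl 4-(benzyloxy)-3-methoxy-5-(2-oxoethyl)benzoate | COC(=O)c1cc(CC=O)c(OCc2ccccc2)c(OC)c1 | intermediate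
7 | [2-(benzyloxy)-3-methoxy-5-(methoxycarbonyl)phenyl]acetic acid | COC(=O)c1cc(CC(=O)O)c(OCc2ccccc2)c(OC)c1 | intermediate
8 | (4S)-4-benzyl-1,3-oxazolidin-2-one | O=C1N[C@@H](Cc2ccccc2)CO1 | starting material
9 | mixed anhydride of 7 with pivalic acid (not isolated) | CC(C)(C)C(=O)OC(=O)Cc1cc(C(=O)OC)cc(OC)c1OCc1ccccc1 | intermediate
10 | methyl 4-(benzyloxy)-3-{2-[(4S)-4-benzyl-2-oxo-1,3-oxazolidin-3-yl]-2-oxoethyl}-5-methoxybenzoate | COC(=O)c1cc(CC(=O)N2[C@@H](Cc3ccccc3)COC2=O)c(OCc2ccccc2)c(OC)c1 | intermediate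
11 | 4-(benzyloxy)-3-methoxybenzaldehyde | COc1cc(C=O)ccc1OCc1ccccc1 | starting material
12 | (Z)-dibutylboron enolate of 10 (not isolated) | CCCCB(CCCC)O/C(=C\c1cc(C(=O)OC)cc(OC)c1OCc1ccccc1)N1[C@@H](Cc2ccccc2)COC1=O | intermediate
13 | O-dibutylboron aldolate of 14 (not isolated) | COc1cc([C@@H](OB(CCCC)CCCC)[C@@H](C(=O)N2[C@@H](Cc3ccccc3)COC2=O)c2cc(C(=O)OC)cc(OC)c2OCc2ccccc2)ccc1OCc1ccccc1 | intermediate
14 | methyl 4-(benzyloxy)-3-{(2S,3S)-1-[(4S)-4-benzyl-2-oxo-1,3-oxazolidin-3-yl]-3-[4-(benzyloxy)-3-methoxyphenyl]-3-hydroxy-1-oxopropan-2-yl}-5-methoxybenzoate | COc1cc([C@@H](O)[C@@H](C(=O)N2[C@@H](Cc3ccccc3)COC2=O)c2cc(C(=O)OC)cc(OC)c2OCc2ccccc2)ccc1OCc1ccccc1 | intermediate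
15 | methyl 4-(benzyloxy)-3-{(1S,2R)-1-[4-(benzyloxy)-3-methoxyphenyl]-1,3-dihydroxypropan-2-yl}-5-methoxybenzoate | COc1cc([C@@H](O)[C@@H](CO)c2cc(C(=O)OC)cc(OC)c2OCc2ccccc2)ccc1OCc1ccccc1 | intermediate
16 | methyl 4-hydroxy-3-[(1S,2R)-1,3-dihydroxy-1-(4-hydroxy-3-methoxyphenyl)propan-2-yl]-5-methoxybenzoate | COc1cc([C@@H](O)[C@@H](CO)c2cc(C(=O)OC)cc(OC)c2O)ccc1O | intermediate
17 | methyl (2S,3R)-2-(4-hydroxy-3-methoxyphenyl)-3-(hydroxymethyl)-7-methoxy-2,3-dihydro-1-benzofuran-5-carboxylate | COc1cc([C@H]2Oc3c(OC)cc(C(=O)OC)cc3[C@@H]2CO)ccc1O | intermediate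
18 | methyl (2S,3R)-2-{4-[(tert-butyldimethylsilyl)oxy]-3-methoxyphenyl}-3-{[(tert-butyldimethylsilyl)oxy]methyl}-7-methoxy-2,3-dihydro-1-benzofuran-5-carboxylate | COc1cc([C@H]2Oc3c(OC)cc(C(=O)OC)cc3[C@@H]2CO[Si](C)(C)C(C)(C)C)ccc1O[Si](C)(C)C(C)(C)C | intermediate
19 | [(2S,3R)-2-{4-[(tert-butyldimethylsilyl)oxy]-3-methoxyphenyl}-3-{[(tert-butyldimethylsilyl)oxy]methyl}-7-methoxy-2,3-dihydro-1-benzofuran-5-yl]methanol | COc1cc([C@H]2Oc3c(OC)cc(CO)cc3[C@@H]2CO[Si](C)(C)C(C)(C)C)ccc1O[Si](C)(C)C(C)(C)C | intermediate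
20 | (2S,3R)-2-{4-[(tert-butyldimethylsilyl)oxy]-3-methoxyphenyl}-3-{[(tert-butyldimethylsilyl)oxy]methyl}-7-methoxy-2,3-dihydro-1-benzofuran-5-carbaldehyde | COc1cc([C@H]2Oc3c(OC)cc(C=O)cc3[C@@H]2CO[Si](C)(C)C(C)(C)C)ccc1O[Si](C)(C)C(C)(C)C | intermediate
21 | (4-hydroxy-3-methoxyphenyl)acetic acid (homovanillic acid) | COc1cc(CC(=O)O)ccc1O | starting material
22 | tert-butyldimethylsilyl {4-[(tert-butyldimethylsilyl)oxy]-3-methoxyphenyl}acetate (not isolated) | COc1cc(CC(=O)O[Si](C)(C)C(C)(C)C)ccc1O[Si](C)(C)C(C)(C)C | intermediate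
23 | {4-[(tert-butyldimethylsilyl)oxy]-3-methoxyphenyl}acetic acid | COc1cc(CC(=O)O)ccc1O[Si](C)(C)C(C)(C)C | intermediate
24 | mixed anhydride of 23 with pivalic acid (not isolated) | CC(C)(C)C(=O)OC(=O)Cc1ccc(O[Si](C)(C)C(C)(C)C)c(OC)c1 | intermediate
25 | (4S)-4-benzyl-3-({4-[(tert-butyldimethylsilyl)oxy]-3-methoxyphenyl}acetyl)-1,3-oxazolidin-2-one | COc1cc(CC(=O)N2[C@@H](Cc3ccccc3)COC2=O)ccc1O[Si](C)(C)C(C)(C)C | intermediate
26 | (Z)-dibutylboron enolate of 25 (not isolated) | CCCCB(CCCC)O/C(=C\c1ccc(O[Si](C)(C)C(C)(C)C)c(OC)c1)N1[C@@H](Cc2ccccc2)COC1=O | intermediate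
27 | O-dibutylboron aldolate of 28 (not isolated) | COc1cc([C@H]2Oc3c(OC)cc([C@@H](OB(CCCC)CCCC)[C@@H](C(=O)N4[C@@H](Cc5ccccc5)COC4=O)c4ccc(O[Si](C)(C)C(C)(C)C)c(OC)c4)cc3[C@@H]2CO[Si](C)(C)C(C)(C)C)ccc1O[Si](C)(C)C(C)(C)C | intermediate
28 | (4S)-4-benzyl-3-[(2S,3S)-2-{4-[(tert-butyldimethylsilyl)oxy]-3-methoxyphenyl}-3-[(2S,3R)-2-{4-[(tert-butyldimethylsilyl)oxy]-3-methoxyphenyl}-3-{[(tert-butyldimethylsilyl)oxy]methyl}-7-methoxy-2,3-dihydro-1-benzofuran-5-yl]-3-hydroxypropanoyl]-1,3-oxazolidin-2-one | COc1cc([C@H]2Oc3c(OC)cc([C@@H](O)[C@@H](C(=O)N4[C@@H](Cc5ccccc5)COC4=O)c4ccc(O[Si](C)(C)C(C)(C)C)c(OC)c4)cc3[C@@H]2CO[Si](C)(C)C(C)(C)C)ccc1O[Si](C)(C)C(C)(C)C | intermediate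
29 | (1S,2R)-2-{4-[(tert-butyldimethylsilyl)oxy]-3-methoxyphenyl}-1-[(2S,3R)-2-{4-[(tert-butyldimethylsilyl)oxy]-3-methoxyphenyl}-3-{[(tert-butyldimethylsilyl)oxy]methyl}-7-methoxy-2,3-dihydro-1-benzofuran-5-yl]propane-1,3-diol | COc1cc([C@H]2Oc3c(OC)cc([C@@H](O)[C@@H](CO)c4ccc(O[Si](C)(C)C(C)(C)C)c(OC)c4)cc3[C@@H]2CO[Si](C)(C)C(C)(C)C)ccc1O[Si](C)(C)C(C)(C)C | intermediate
30 | (1S,2R)-1-[(2S,3R)-2-(4-hydroxy-3-methoxyphenyl)-3-(hydroxymethyl)-7-methoxy-2,3-dihydro-1-benzofuran-5-yl]-2-(4-hydroxy-3-methoxyphenyl)propane-1,3-diol | COc1cc([C@H]2Oc3c(OC)cc([C@@H](O)[C@@H](CO)c4ccc(O)c(OC)c4)cc3[C@@H]2CO)ccc1O | target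

## Step count and risks

Total steps: 18. Longest linear sequence: 16 steps (steps 1–13, then 16–18); the side branch is steps 14–15.

**Step 16 (fragment-joining aldol).** The aldehyde 20 is electron-rich and precious, so incomplete conversion, retro-aldol on work-up or eroded diastereoselectivity are the main dangers. The fallback sets out from acid 23 and returns at diol 29. Acid 23 is coupled to (4S)-4-benzyl-1,3-thiazolidine-2-thione (EDC·HCl, DMAP, CH2Cl2) to give the N-acyl thiazolidinethione F1. Soft enolisation with TiCl4, i-Pr2NEt and N-methylpyrrolidinone (CH2Cl2, 0 °C) gives the chlorotitanium Z-enolate F2. This more nucleophilic enolate adds to 20 at −78 → 0 °C in the Evans-syn sense to give the (2S,3S) thiazolidinethione aldol adduct F3. The thione auxiliary is then cleaved directly with NaBH4 in THF/EtOH to give 29.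

**Step 10 (acid ring closure).** Acid may cause loss of formaldehyde to a stilbene, or oligomerisation of the cation. The fallback sets out from 16 and returns at 17, closing the ring under basic conditions instead. Peracetylation (Ac2O, pyridine, DMAP) gives the tetraacetate F4. Piperidine in THF at rt removes only the two aryl acetates to give the bis-phenol diacetate F5. In the same flask the para-phenoxide expels the benzylic acetate (1,6-elimination) to give the para-quinone methide F6. The ring B phenoxide closes onto F6 by 5-exo oxa-Michael addition to give the trans acetate F7. K2CO3 in MeOH then removes the remaining acetate to give 17.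

**Step 8 (reductive auxiliary removal next to an ester).** Basic borohydride may trigger retro-aldol of the electron-rich benzylic aldolate or start to reduce the methyl ester. The fallback sets out from 14 and returns at 15. LiOH/H2O2 (THF/H2O, 0 °C) hydrolyses the imide to the β-hydroxy acid F8. BH3·SMe2 (THF, 0 °C → rt) then reduces the carboxylic acid selectively in the presence of the methyl ester to give 15.

## Further compounds

F1 | step 16 | (4S)-4-benzyl-3-({4-[(tert-butyldimethylsilyl)oxy]-3-methoxyphenyl}acetyl)-1,3-thiazolidine-2-thione | COc1cc(CC(=O)N2[C@@H](Cc3ccccc3)CSC2=S)ccc1O[Si](C)(C)C(C)(C)C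
F2 | step 16 | (Z)-trichlorotitanium enolate of F1 | Cl[Ti](Cl)(Cl)O/C(=C\c1ccc(O[Si](C)(C)C(C)(C)C)c(OC)c1)N1[C@@H](Cc2ccccc2)CSC1=S
F3 | step 16 | (2S,3S)-2-{4-[(tert-butyldimethylsilyl)oxy]-3-methoxyphenyl}-3-[(2S,3R)-2-{4-[(tert-butyldimethylsilyl)oxy]-3-methoxyphenyl}-3-{[(tert-butyldimethylsilyl)oxy]methyl}-7-methoxy-2,3-dihydro-1-benzofuran-5-yl]-3-hydroxy-1-[(4S)-4-benzyl-2-thioxo-1,3-thiazolidin-3-yl]propan-1-one | COc1cc([C@H]2Oc3c(OC)cc([C@@H](O)[C@@H](C(=O)N4[C@@H](Cc5ccccc5)CSC4=S)c4ccc(O[Si](C)(C)C(C)(C)C)c(OC)c4)cc3[C@@H]2CO[Si](C)(C)C(C)(C)C)ccc1O[Si](C)(C)C(C)(C)C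
F4 | step 10 | methyl 4-acetoxy-3-[(1S,2R)-1,3-diacetoxy-1-(4-acetoxy-3-methoxyphenyl)propan-2-yl]-5-methoxybenzoate | COc1cc([C@@H](OC(C)=O)[C@@H](COC(C)=O)c2cc(C(=O)OC)cc(OC)c2OC(C)=O)ccc1OC(C)=O
F5 | step 10 | methyl 3-[(1S,2R)-1,3-diacetoxy-1-(4-hydroxy-3-methoxyphenyl)propan-2-yl]-4-hydroxy-5-methoxybenzoate | COc1cc([C@@H](OC(C)=O)[C@@H](COC(C)=O)c2cc(C(=O)OC)cc(OC)c2O)ccc1O
F6 | step 10 | methyl 3-[(2R)-1-acetoxy-3-(3-methoxy-4-oxocyclohexa-2,5-dien-1-ylidene)propan-2-yl]-4-hydroxy-5-methoxybenzoate (para-quinone methide, mixture of exocyclic double-bond isomers, not isolated) | COC1=CC(=C[C@@H](COC(C)=O)c2cc(C(=O)OC)cc(OC)c2O)C=CC1=O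
F7 | step 10 | methyl (2S,3R)-3-(acetoxymethyl)-2-(4-hydroxy-3-methoxyphenyl)-7-methoxy-2,3-dihydro-1-benzofuran-5-carboxylate | COc1cc([C@H]2Oc3c(OC)cc(C(=O)OC)cc3[C@@H]2COC(C)=O)ccc1O
F8 | step 8 | (2S,3S)-2-[2-(benzyloxy)-3-methoxy-5-(methoxycarbonyl)phenyl]-3-[4-(benzyloxy)-3-methoxyphenyl]-3-hydroxypropanoic acid | COc1cc([C@@H](O)[C@@H](C(=O)O)c2cc(C(=O)OC)cc(OC)c2OCc2ccccc2)ccc1OCc1ccccc1
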